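**Retrosynthetic overview**
- Feature: in eudesmane numbering, the fusion bond C5–C10 of the trans-decalin (ring A = C1–C5, C10; ring B = C5–C10) has the 1β-hydroxyl and the quaternary C10 (methyl C14) on one side and the exocyclic C4=C15 methylene on the other. A germacrane leaves this pattern when its C1–C10 epoxide opens and C10 bonds to C5 of a C4=C5 alkene.
- Late disconnections: the O6 acrylate ester and the C12 methyl ester go back to the trans-fused 6α,12-lactone of a 1β-hydroxy-3β-silyloxyeudesmanolide.
- Key disconnection: C5–C10, which leads back to the 3β-silyloxy-1β,10α-epoxygermacrolide. Trivalent titanium closes rings A and B together.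
- Ring order: ten-membered carbocycle (C6–C7, allylchromium plus enal), then lactone (oxidation of the 6,12-diol), then epoxide, then rings A and B at once. The lactone is opened at the end.
- Chain: C3 comes from asymmetric allylboration of a C5 enal, E-C1=C10 from an orthoester Claisen rearrangement, and C11–C13 from a 2-lithioallyl ether.

Key step: step 16

Remark: germacrane/eudesmane numbering is used throughout. Centres that are erased again (the carbinol carbons of 8, 11, 13 and 20–23, and the lactol carbon of 27) are carried as epimer mixtures and written without configuration.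

**Step 1**
Reactants: 1 (tert-butyldimethylsilyloxy)acetaldehyde; 2 2-(triphenylphosphoranylidene)propanal
Product: 3 (E)-4-(tert-butyldimethylsilyloxy)-2-methylbut-2-enal
Conditions: toluene, 80 °C
Reagents that add atoms: none
Why: Wittig olefination with a stabilised ylide is E-selective and stops after one homologation because the α-branched enal 3 is far less electrophilic than 1, which fixes the later C4=C5 geometry (C3 trans to C6).

**Step 2**
Reactants: 3 (E)-4-(tert-butyldimethylsilyloxy)-2-methylbut-2-enal; 4 (−)-B-allyldiisopinocampheylborane (antipode derived from (+)-α-pinene)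
Product: 6 (4S,5E)-7-(tert-butyldimethylsilyloxy)-5-methylhepta-1,5-dien-4-ol, via diisopinocampheylborinate 5 (not isolated)
Conditions: Et2O, −78 °C; then 3 M NaOH, 30% H2O2, 0 °C to rt
Reagents that add atoms: none
Why: Brown allylboration passes through a closed chair transition state in which the isopinocampheyl groups choose the aldehyde face, and this antipode, in the sense known for aryl and alkenyl aldehydes, gives the (S)-carbinol that becomes C3 (3β-oxygen).

**Step 3**
Reactants: 6 (4S,5E)-7-(tert-butyldimethylsilyloxy)-5-methylhepta-1,5-dien-4-ol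
Product: 7 (4S,5E)-4,7-bis(tert-butyldimethylsilyloxy)-5-methylhepta-1,5-diene
Conditions: TBSCl, imidazole, DMF, rt
Reagents that add atoms: tert-butyldimethylsilyl chloride, C[Si](C)(Cl)C(C)(C)C
Why: Imidazole-promoted silylation of a secondary allylic alcohol is routine and does not touch C3.

**Step 4**
Reactants: 7 (4S,5E)-4,7-bis(tert-butyldimethylsilyloxy)-5-methylhepta-1,5-diene
Product: 9 (3S,4E)-3,6-bis(tert-butyldimethylsilyloxy)-4-methylhex-4-enal, via 1,2-diol 8 (not isolated)
Conditions: OsO4 (2 mol %), NaIO4, 2,6-lutidine, dioxane–H2O, rt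
Reagents that add atoms: OsO4, O=[Os](=O)(=O)=O (carries the oxygen); NaIO4, [Na+].[O-]I(=O)(=O)=O (restores it)
Why: In this Lemieux–Johnson cleavage OsO4 should take the open monosubstituted alkene, because the trisubstituted one is shielded and inductively deactivated by two allylic silyloxy groups, and 2,6-lutidine keeps the medium neutral for the β-silyloxy aldehyde.

**Step 5**
Reactants: 9 (3S,4E)-3,6-bis(tert-butyldimethylsilyloxy)-4-methylhex-4-enal; 10 isopropenylmagnesium bromide
Product: 11 (5S,6E)-5,8-bis(tert-butyldimethylsilyloxy)-2,6-dimethylocta-1,6-dien-3-ol (C3 epimers)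
Conditions: THF, −78 °C; aq. NH4Cl
Reagents that add atoms: none
Why: Grignard 1,2-addition brings in C10, C14 and C9, and the new carbinol centre (later C1) needs no control because step 6 turns it into an alkene carbon.

**Step 6**
Reactants: 11 (5S,6E)-5,8-bis(tert-butyldimethylsilyloxy)-2,6-dimethylocta-1,6-dien-3-ol; 12 triethyl orthoacetate
Product: 14 ethyl (4E,7S,8E)-7,10-bis(tert-butyldimethylsilyloxy)-4,8-dimethyldeca-4,8-dienoate, via ketene acetal 13 (not isolated)
Conditions: EtCO2H (cat.), neat 12, 140 °C, EtOH distilled off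
Reagents that add atoms: none
Why: The Johnson orthoester Claisen rearrangement forms C8–C9 through a chair transition state with the carbinol substituent equatorial, which gives the E-trisubstituted C1=C10 alkene.

**Step 7**
Reactants: 14 ethyl (4E,7S,8E)-7,10-bis(tert-butyldimethylsilyloxy)-4,8-dimethyldeca-4,8-dienoate
Product: 15 (4E,7S,8E)-7,10-bis(tert-butyldimethylsilyloxy)-4,8-dimethyldeca-4,8-dienal
Conditions: i-Bu2AlH (1.05 equiv), CH2Cl2, −78 °C; aq. KNa tartrate
Reagents that add atoms: none
Why: Partial ester reduction stops at the tetrahedral aluminium hemiacetal at −78 °C, and this collapses to the C7 aldehyde only on work-up.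

**Step 8**
Reactants: 16 4-methoxybenzyl alcohol; 17 2,3-dibromopropene
Product: 18 2-bromoallyl 4-methoxybenzyl ether
Conditions: NaH, THF–DMF, 0 °C to rt
Reagents that add atoms: none
Why: In this Williamson ether synthesis the alkoxide displaces only the allylic bromide, and the vinylic bromide is inert.

**Step 9**
Reactants: 15 (4E,7S,8E)-7,10-bis(tert-butyldimethylsilyloxy)-4,8-dimethyldeca-4,8-dienal; 18 2-bromoallyl 4-methoxybenzyl ether
Product: 21 (6E,9S,10E)-9,12-bis(tert-butyldimethylsilyloxy)-2-[(4-methoxybenzyloxy)methyl]-6,10-dimethyldodeca-1,6,10-trien-3-yl diethyl phosphate (C3 epimers), via alkenyllithium 19 (not isolated), via lithium alkoxide 20 (not isolated)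
Conditions: 18, t-BuLi (2 equiv per 18), Et2O, −78 °C; 15, −78 °C; ClP(O)(OEt)2, −78 to 0 °C
Reagents that add atoms: diethyl chlorophosphate, CCOP(=O)(Cl)OCC
Why: Bromine–lithium exchange, 1,2-addition of the alkenyllithium and O-phosphorylation of the alkoxide in one flask attach C11–C13 and install the allylic leaving group at C7, whose configuration is lost again in step 12.

**Step 10**
Reactants: 21 the bis-silyl allylic phosphate
Product: 22 (6E,9S,10E)-9-(tert-butyldimethylsilyloxy)-12-hydroxy-2-[(4-methoxybenzyloxy)methyl]-6,10-dimethyldodeca-1,6,10-trien-3-yl diethyl phosphate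
Conditions: HF·pyridine, excess pyridine, THF, 0 °C
Reagents that add atoms: none
Why: Buffered fluoride desilylation discriminates by steric access, so the primary allylic silyl ether at C6 falls well before the secondary one at C3, and phosphate and PMB ether are inert.

**Step 11**
Reactants: 22 the C6 allylic alcohol
Product: 23 (6E,9S,10E)-9-(tert-butyldimethylsilyloxy)-2-[(4-methoxybenzyloxy)methyl]-6,10-dimethyl-12-oxododeca-1,6,10-trien-3-yl diethyl phosphate
Conditions: MnO2, CH2Cl2, rt
Reagents that add atoms: none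
Why: MnO2 oxidation of a primary allylic alcohol is neutral, keeps the E geometry and stops at the enal.

**Step 12**
Reactants: 23 the enal allylic phosphate
Product: 25 3β-(tert-butyldimethylsilyloxy)-12-(4-methoxybenzyloxy)germacra-1(10)E,4E,11(13)-trien-6α-ol (side chain on C7 β), via allylchromium dichloride 24 (not isolated)
Conditions: CrCl2 (10 equiv), LiI (0.5 equiv), THF–DMPU, syringe-pump addition of 23 (final about 2 mM), rt; aq. NH4Cl
Reagents that add atoms: none
Why: In this intramolecular Nozaki–Hiyama allylchromium addition (allylic phosphate/iodide variant, high dilution) the equilibrating allylchromium reacts at its γ-carbon C7 through a Zimmerman–Traxler chair from the geometry with C8 trans to CH2Cr, which sets the anti C6/C7 relation, while attack on the Si face of the enal is expected from the crown-like folding that keeps the C3 silyloxy group pseudo-equatorial; C12 is carried as an ether because 2-alkoxycarbonyl allylchromium reagents add syn and would lead to the cis-lactone.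

**Step 13**
Reactants: 25 the macrocyclic PMB ether
Product: 26 3β-(tert-butyldimethylsilyloxy)germacra-1(10)E,4E,11(13)-triene-6α,12-diol
Conditions: DDQ, CH2Cl2–pH 7 phosphate buffer, 0 °C
Reagents that add atoms: none
Why: Oxidative PMB cleavage starts at the electron-rich benzyl ether, which is oxidised more easily than the trisubstituted alkenes, and the buffer keeps acid away from the 1,5-diene.

**Step 14**
Reactants: 26 the 6α,12-diol
Product: 28 3β-(tert-butyldimethylsilyloxy)germacra-1(10)E,4E,11(13)-trien-6α,12-olide, via lactol 27 (not isolated)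
Conditions: TEMPO (cat.), PhI(OAc)2, CH2Cl2, rt
Reagents that add atoms: none
Why: In this oxoammonium-mediated oxidative lactonisation of a 1,4-diol the primary allylic alcohol is oxidised first, the aldehyde closes on the 6α-hydroxyl and the lactol is oxidised again, so the trans ring fusion follows from C6 and C7 as set in step 12.

**Step 15**
Reactants: 28 the germacrolide
Product: 29 3β-(tert-butyldimethylsilyloxy)-1β,10α-epoxygermacra-4E,11(13)-dien-6α,12-olide
Conditions: mCPBA (1 equiv), NaHCO3, CH2Cl2, 0 °C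
Reagents that add atoms: 3-chloroperoxybenzoic acid, OOC(=O)c1cccc(Cl)c1
Why: Prilezhaev epoxidation picks C1=C10 as the only electron-rich alkene (C4=C5 has two allylic oxygens, C11=C13 is conjugated), and attack on its outer face in the crown conformer sets C1 and C10 as the 1β,10α-epoxide.

**Step 16**
Reactants: 29 3β-(tert-butyldimethylsilyloxy)-1β,10α-epoxygermacra-4E,11(13)-dien-6α,12-olide
Product: 31 1β-hydroxy-3β-(tert-butyldimethylsilyloxy)eudesma-4(15),11(13)-dien-6α,12-olide, via titanium alkoxide 30 (not isolated)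
Conditions: Cp2TiCl2 (2.5 equiv), Mn (8 equiv), dry deoxygenated THF, rt, slow addition of 29; then cold 0.5 M HCl
Reagents that add atoms: none
Why: Cp2TiCl, formed from Cp2TiCl2 and Mn, gives one electron to the epoxide and cleaves C10–O rather than C1–O because this yields the tertiary radical, while O1 stays bound to tetravalent titanium and C1 keeps its configuration. The C10 radical then bonds across the ring to C5, which creates C5–C10 and both six-membered rings at once: counted in ring A (C10, C1, C2, C3, C4, C5) the closure is 6-endo, since both alkene carbons end inside that ring, and counted in ring B (C10, C9, C8, C7, C6, C5) it is 6-exo, since C4 stays outside. The closest known reaction type is the titanocene-mediated reductive epoxide opening with radical cyclisation (Nugent–RajanBabu chemistry), which is known in this transannular form for 1,10-epoxygermacrolides without a C3 substituent. C10 and C5 are controlled by the chair–chair folding of the ten-membered ring, which the trans-fused lactone holds with C14 and C15 both on the β face, so C14 ends β on C10, H5 ends α and the decalin is trans. A second Cp2TiCl ends the tertiary C4 radical by taking a hydrogen of the exposed C15 methyl, either directly or through β-hydride loss from the alkyltitanium, and this gives C4=C15 and Cp2Ti(H)Cl. The step needs this regioselective ending and intact C3–O and acrylate units: exclusion of water prevents reduction of the radical, the equatorial 3β-silyloxy group lies near the nodal plane of the C4 radical and is poorly aligned for β-loss, H3 and H5 are more hindered than the methyl hydrogens, and C10 cannot reach C13.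

**Step 17**
Reactants: 31 the 1β-hydroxyeudesmanolide
Product: 32 3β-(tert-butyldimethylsilyloxy)-1β-(triethylsilyloxy)eudesma-4(15),11(13)-dien-6α,12-olide
Conditions: TESOTf, 2,6-lutidine, CH2Cl2, −78 to 0 °C
Reagents that add atoms: triethylsilyl triflate, CC[Si](CC)(CC)OS(=O)(=O)C(F)(F)F
Why: Silyl triflate silylation is strong enough for the equatorial hydroxyl next to quaternary C10, and it ensures that O6 will be the only free hydroxyl at the acylation stage.

**Step 18**
Reactants: 32 the bis-silyl lactone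
Product: 34 methyl 6α-hydroxy-3β-(tert-butyldimethylsilyloxy)-1β-(triethylsilyloxy)eudesma-4(15),11(13)-dien-12-oate, via potassium carboxylate 33 (not isolated)
Conditions: KOH (1.1 equiv), THF–H2O, 0 °C to rt; evaporation, toluene azeotrope; MeI, DMF, 0 °C to rt
Reagents that add atoms: potassium hydroxide, [K+].[OH-]; iodomethane, CI
Why: Saponification breaks only the acyl C12–O bond of the strained trans-fused lactone (C6 and C7 untouched) and gives a carboxylate whose acrylate no longer accepts nucleophiles, and SN2 O-methylation in DMF then forms the ester without the acid that would drive relactonisation.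

**Step 19**
Reactants: 35 methyl 2-(hydroxymethyl)acrylate
Product: 36 methyl 2-[(tert-butyldimethylsilyloxy)methyl]acrylate
Conditions: TBSCl, imidazole, CH2Cl2, 0 °C to rt
Reagents that add atoms: tert-butyldimethylsilyl chloride, C[Si](C)(Cl)C(C)(C)C
Why: This is routine silylation of a primary allylic alcohol.

**Step 20**
Reactants: 36 methyl 2-[(tert-butyldimethylsilyloxy)methyl]acrylate
Product: 37 2-[(tert-butyldimethylsilyloxy)methyl]acrylic acid
Conditions: LiOH, THF–H2O, 0 °C; 1 M HCl to pH 4
Reagents that add atoms: lithium hydroxide, [Li+].[OH-]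
Why: Ester saponification at 0 °C is faster than conjugate addition to the α-substituted acrylate, and the silyl ether survives the brief, mild acidification.

**Step 21**
Reactants: 34 the 6α-hydroxy methyl ester; 37 2-[(tert-butyldimethylsilyloxy)methyl]acrylic acid
Product: 39 methyl 6α-{2-[(tert-butyldimethylsilyloxy)methyl]acryloyloxy}-3β-(tert-butyldimethylsilyloxy)-1β-(triethylsilyloxy)eudesma-4(15),11(13)-dien-12-oate, via mixed anhydride 38 (not isolated)
Conditions: 37, 2,4,6-Cl3C6H2COCl, Et3N, toluene, rt; then 34, DMAP, toluene, rt to 40 °C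
Reagents that add atoms: none
Why: Yamaguchi esterification delivers a highly active acylpyridinium to the hindered equatorial 6α-hydroxyl with retention at C6, and it should outrun the base-induced return to the lactone.

**Step 22**
Reactants: 39 the tris-silyl diester
Product: 40 methyl 1β,3β-dihydroxy-6α-[2-(hydroxymethyl)acryloyloxy]eudesma-4(15),11(13)-dien-12-oate (CNP0247525.1)
Conditions: HF·pyridine, THF, 0 °C to rt
Reagents that add atoms: none
Why: Global fluoride desilylation under weakly acidic conditions removes all three silyl ethers without the acyl migration, Michael addition or lactonisation that a basic fluoride source could start.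

**Compound list**
1 | (tert-butyldimethylsilyloxy)acetaldehyde | O=CCO[Si](C)(C)C(C)(C)C | starting material
2 | 2-(triphenylphosphoranylidene)propanal | CC(C=O)=P(c1ccccc1)(c1ccccc1)c1ccccc1 | starting material
3 | (E)-4-(tert-butyldimethylsilyloxy)-2-methylbut-2-enal | O=C/C(C)=C/CO[Si](C)(C)C(C)(C)C | intermediate
4 | (−)-B-allyldiisopinocampheylborane | C=CCB([C@@H]1C[C@@H]2C[C@H]([C@H]1C)C2(C)C)[C@@H]1C[C@@H]2C[C@H]([C@H]1C)C2(C)C | starting material
5 | diisopinocampheylborinate of 6 | C=CC[C@H](OB([C@@H]1C[C@@H]2C[C@H]([C@H]1C)C2(C)C)[C@@H]1C[C@@H]2C[C@H]([C@H]1C)C2(C)C)/C(C)=C/CO[Si](C)(C)C(C)(C)C | intermediate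
6 | (4S,5E)-7-(tert-butyldimethylsilyloxy)-5-methylhepta-1,5-dien-4-ol | C=CC[C@H](O)/C(C)=C/CO[Si](C)(C)C(C)(C)C | intermediate
7 | (4S,5E)-4,7-bis(tert-butyldimethylsilyloxy)-5-methylhepta-1,5-diene | C=CC[C@H](O[Si](C)(C)C(C)(C)C)/C(C)=C/CO[Si](C)(C)C(C)(C)C | intermediate
8 | (4S,5E)-4,7-bis(tert-butyldimethylsilyloxy)-5-methylhept-5-ene-1,2-diol | OCC(O)C[C@H](O[Si](C)(C)C(C)(C)C)/C(C)=C/CO[Si](C)(C)C(C)(C)C | intermediate
9 | (3S,4E)-3,6-bis(tert-butyldimethylsilyloxy)-4-methylhex-4-enal | O=CC[C@H](O[Si](C)(C)C(C)(C)C)/C(C)=C/CO[Si](C)(C)C(C)(C)C | intermediate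
10 | isopropenylmagnesium bromide | C=C(C)[Mg]Br | starting material
11 | (5S,6E)-5,8-bis(tert-butyldimethylsilyloxy)-2,6-dimethylocta-1,6-dien-3-ol | C=C(C)C(O)C[C@H](O[Si](C)(C)C(C)(C)C)/C(C)=C/CO[Si](C)(C)C(C)(C)C | intermediate
12 | triethyl orthoacetate | CC(OCC)(OCC)OCC | starting material
13 | 1-ethoxyvinyl ether (ketene acetal) of 11 | C=C(OCC)OC(C(C)=C)C[C@H](O[Si](C)(C)C(C)(C)C)/C(C)=C/CO[Si](C)(C)C(C)(C)C | intermediate
14 | ethyl (4E,7S,8E)-7,10-bis(tert-butyldimethylsilyloxy)-4,8-dimethyldeca-4,8-dienoate | CCOC(=O)CC/C(C)=C/C[C@H](O[Si](C)(C)C(C)(C)C)/C(C)=C/CO[Si](C)(C)C(C)(C)C | intermediate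
15 | (4E,7S,8E)-7,10-bis(tert-butyldimethylsilyloxy)-4,8-dimethyldeca-4,8-dienal | O=CCC/C(C)=C/C[C@H](O[Si](C)(C)C(C)(C)C)/C(C)=C/CO[Si](C)(C)C(C)(C)C | intermediate
16 | 4-methoxybenzyl alcohol | COc1ccc(CO)cc1 | starting material
17 | 2,3-dibromopropene | C=C(Br)CBr | starting material
18 | 2-bromoallyl 4-methoxybenzyl ether | C=C(Br)COCc1ccc(OC)cc1 | intermediate
19 | 2-lithioallyl 4-methoxybenzyl ether | [Li]C(=C)COCc1ccc(OC)cc1 | intermediate
20 | lithium alkoxide of the C7 carbinol | [Li]OC(CC/C(C)=C/C[C@H](O[Si](C)(C)C(C)(C)C)/C(C)=C/CO[Si](C)(C)C(C)(C)C)C(=C)COCc1ccc(OC)cc1 | intermediate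
21 | (6E,9S,10E)-9,12-bis(tert-butyldimethylsilyloxy)-2-[(4-methoxybenzyloxy)methyl]-6,10-dimethyldodeca-1,6,10-trien-3-yl diethyl phosphate | CCOP(=O)(OCC)OC(CC/C(C)=C/C[C@H](O[Si](C)(C)C(C)(C)C)/C(C)=C/CO[Si](C)(C)C(C)(C)C)C(=C)COCc1ccc(OC)cc1 | intermediate
22 | (6E,9S,10E)-9-(tert-butyldimethylsilyloxy)-12-hydroxy-2-[(4-methoxybenzyloxy)methyl]-6,10-dimethyldodeca-1,6,10-trien-3-yl diethyl phosphate | CCOP(=O)(OCC)OC(CC/C(C)=C/C[C@H](O[Si](C)(C)C(C)(C)C)/C(C)=C/CO)C(=C)COCc1ccc(OC)cc1 | intermediate
23 | (6E,9S,10E)-9-(tert-butyldimethylsilyloxy)-2-[(4-methoxybenzyloxy)methyl]-6,10-dimethyl-12-oxododeca-1,6,10-trien-3-yl diethyl phosphate | CCOP(=O)(OCC)OC(CC/C(C)=C/C[C@H](O[Si](C)(C)C(C)(C)C)/C(C)=C/C=O)C(=C)COCc1ccc(OC)cc1 | intermediate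
24 | allylchromium dichloride (Cr on C13, C8 trans to CH2Cr) | Cl[Cr](Cl)C/C(COCc1ccc(OC)cc1)=C/CC/C(C)=C/C[C@H](O[Si](C)(C)C(C)(C)C)/C(C)=C/C=O | intermediate
25 | 3β-(tert-butyldimethylsilyloxy)-12-(4-methoxybenzyloxy)germacra-1(10)E,4E,11(13)-trien-6α-ol | C/C1=C\C[C@H](O[Si](C)(C)C(C)(C)C)/C(C)=C/[C@@H](O)[C@H](C(=C)COCc2ccc(OC)cc2)CC1 | intermediate
26 | 3β-(tert-butyldimethylsilyloxy)germacra-1(10)E,4E,11(13)-triene-6α,12-diol | C/C1=C\C[C@H](O[Si](C)(C)C(C)(C)C)/C(C)=C/[C@@H](O)[C@H](C(=C)CO)CC1 | intermediate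
27 | 6α,12-lactol of 26 | C/C1=C\C[C@H](O[Si](C)(C)C(C)(C)C)/C(C)=C/[C@H]2OC(O)C(=C)[C@@H]2CC1 | intermediate
28 | 3β-(tert-butyldimethylsilyloxy)germacra-1(10)E,4E,11(13)-trien-6α,12-olide | C/C1=C\C[C@H](O[Si](C)(C)C(C)(C)C)/C(C)=C/[C@H]2OC(=O)C(=C)[C@@H]2CC1 | intermediate
29 | 3β-(tert-butyldimethylsilyloxy)-1β,10α-epoxygermacra-4E,11(13)-dien-6α,12-olide | O1[C@@H]2C[C@H](O[Si](C)(C)C(C)(C)C)/C(C)=C/[C@H]3OC(=O)C(=C)[C@@H]3CC[C@@]12C | intermediate
30 | chlorotitanocene 1β-alkoxide of 31 | O1[C@@H]2[C@H]3C(=C)[C@@H](O[Si](C)(C)C(C)(C)C)C[C@@H]([O-])[C@]3(C)CC[C@H]2C(=C)C1=O.[Ti+4].[Cl-].c1cc[cH-]c1.c1cc[cH-]c1 | intermediate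
31 | 1β-hydroxy-3β-(tert-butyldimethylsilyloxy)eudesma-4(15),11(13)-dien-6α,12-olide | O1[C@@H]2[C@H]3C(=C)[C@@H](O[Si](C)(C)C(C)(C)C)C[C@@H](O)[C@]3(C)CC[C@H]2C(=C)C1=O | intermediate
32 | 3β-(tert-butyldimethylsilyloxy)-1β-(triethylsilyloxy)eudesma-4(15),11(13)-dien-6α,12-olide | O1[C@@H]2[C@H]3C(=C)[C@@H](O[Si](C)(C)C(C)(C)C)C[C@@H](O[Si](CC)(CC)CC)[C@]3(C)CC[C@H]2C(=C)C1=O | intermediate
33 | potassium 6α-hydroxy-3β-(tert-butyldimethylsilyloxy)-1β-(triethylsilyloxy)eudesma-4(15),11(13)-dien-12-oate | O[C@@H]1[C@H]2C(=C)[C@@H](O[Si](C)(C)C(C)(C)C)C[C@@H](O[Si](CC)(CC)CC)[C@]2(C)CC[C@H]1C(=C)C(=O)[O-].[K+] | intermediate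
34 | methyl 6α-hydroxy-3β-(tert-butyldimethylsilyloxy)-1β-(triethylsilyloxy)eudesma-4(15),11(13)-dien-12-oate | O[C@@H]1[C@H]2C(=C)[C@@H](O[Si](C)(C)C(C)(C)C)C[C@@H](O[Si](CC)(CC)CC)[C@]2(C)CC[C@H]1C(=C)C(=O)OC | intermediate
35 | methyl 2-(hydroxymethyl)acrylate | C=C(CO)C(=O)OC | starting material
36 | methyl 2-[(tert-butyldimethylsilyloxy)methyl]acrylate | C=C(CO[Si](C)(C)C(C)(C)C)C(=O)OC | intermediate
37 | 2-[(tert-butyldimethylsilyloxy)methyl]acrylic acid | C=C(CO[Si](C)(C)C(C)(C)C)C(=O)O | intermediate
38 | mixed anhydride of 37 and 2,4,6-trichlorobenzoic acid | C=C(CO[Si](C)(C)C(C)(C)C)C(=O)OC(=O)c1c(Cl)cc(Cl)cc1Cl | intermediate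
39 | methyl 6α-{2-[(tert-butyldimethylsilyloxy)methyl]acryloyloxy}-3β-(tert-butyldimethylsilyloxy)-1β-(triethylsilyloxy)eudesma-4(15),11(13)-dien-12-oate | C=C(CO[Si](C)(C)C(C)(C)C)C(=O)O[C@@H]1[C@H]2C(=C)[C@@H](O[Si](C)(C)C(C)(C)C)C[C@@H](O[Si](CC)(CC)CC)[C@]2(C)CC[C@H]1C(=C)C(=O)OC | intermediate
40 | methyl 1β,3β-dihydroxy-6α-[2-(hydroxymethyl)acryloyloxy]eudesma-4(15),11(13)-dien-12-oate | C=C(CO)C(=O)O[C@@H]1[C@H]2C(=C)[C@@H](O)C[C@@H](O)[C@]2(C)CC[C@H]1C(=C)C(=O)OC | target

**Totals**
Total step count: 22.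
Longest linear sequence: 19 steps (steps 1–7, 9–18, 21 and 22).

**Steps most likely to fail**

*Step 16 (key step).*
- What may go wrong: after ring closure the C4 radical may end the wrong way. It could lose H3 to give a silyl enol ether, lose the silyloxy group from an alkyltitanium, or take up hydrogen. The epoxide may also be deoxygenated before it cyclises.
- Fallback: it keeps the C5–C10 disconnection but goes through the cation and separates ring closure from alkene formation. It sets out from 29.
- Dilute HClO4 in aqueous acetone at 0 °C opens the epoxide heterolytically at C10. The same chair–chair folding closes C5–C10, and water captures the C4 cation from the α face to give 1β,4α-dihydroxy-3β-(tert-butyldimethylsilyloxy)eudesm-11(13)-en-6α,12-olide F1.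
- TESOTf and 2,6-lutidine at −78 °C silylate only the secondary hydroxyl and give the 1β-triethylsilyl ether of the 4α-alcohol F2.
- SOCl2 in pyridine at 0 °C dehydrates the equatorial tertiary alcohol by anti elimination. Only the C15 hydrogens can be antiperiplanar to the C4–O bond, so the exocyclic alkene should form. The route is rejoined at 32.

*Step 12.*
- What may go wrong: ring closure may lose to intermolecular coupling and to protonation of the allylchromium. The remote C3 centre may also choose the aldehyde face only weakly, because the gauche contact of a pseudo-equatorial silyloxy group with C15 offsets part of its advantage. The anti diastereomer with both C6 and C7 inverted would then compete.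
- Fallback: substrate control is replaced by reagent control. It sets out from 23, which is closed with a stoichiometric, preformed complex of CrCl2, Et3N and a chiral 2-(2-sulfonamidoaryl)oxazoline ligand, the known asymmetric variant of the allylchromium addition.
- The ligand antipode is chosen to deliver C7 to the Si face of the enal. The fallback comes back at 25 and makes no new compound (F0).

*Step 18.*
- What may go wrong: the γ-hydroxy ester may return to the lactone during methylation or during the slow acylation of step 21. Hydroxide may also add to C13 before the ring opens.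
- Fallback: the lactone is opened by reduction, so C12 cannot relactonise until O6 is acylated. It sets out from 32.
- i-Bu2AlH (CH2Cl2, −78 to 0 °C) gives the 6α,12-diol F3.
- TESCl and imidazole at −20 °C take the primary allylic hydroxyl and give the 12-triethylsilyl ether F4.
- Yamaguchi esterification with 37 gives the 6α-acrylate F5.
- PPTS in MeOH at 0 °C frees only the primary position and gives the 12-alcohol F6.
- MnO2 gives the 12-enal F7, and Pinnick oxidation (NaClO2, NaH2PO4, 2-methyl-2-butene) gives the 12-acid F8.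
- TMSCHN2 in toluene–MeOH then gives 39, where the route is rejoined.

**Further compounds**
F1 | step 16 | 1β,4α-dihydroxy-3β-(tert-butyldimethylsilyloxy)eudesm-11(13)-en-6α,12-olide | O1[C@@H]2[C@H]3[C@](C)(O)[C@@H](O[Si](C)(C)C(C)(C)C)C[C@@H](O)[C@]3(C)CC[C@H]2C(=C)C1=O
F2 | step 16 | 4α-hydroxy-3β-(tert-butyldimethylsilyloxy)-1β-(triethylsilyloxy)eudesm-11(13)-en-6α,12-olide | O1[C@@H]2[C@H]3[C@](C)(O)[C@@H](O[Si](C)(C)C(C)(C)C)C[C@@H](O[Si](CC)(CC)CC)[C@]3(C)CC[C@H]2C(=C)C1=O
F0 | step 12 | none | none
F3 | step 18 | 3β-(tert-butyldimethylsilyloxy)-1β-(triethylsilyloxy)eudesma-4(15),11(13)-diene-6α,12-diol | O[C@@H]1[C@H]2C(=C)[C@@H](O[Si](C)(C)C(C)(C)C)C[C@@H](O[Si](CC)(CC)CC)[C@]2(C)CC[C@H]1C(=C)CO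
F4 | step 18 | 3β-(tert-butyldimethylsilyloxy)-1β,12-bis(triethylsilyloxy)eudesma-4(15),11(13)-dien-6α-ol | O[C@@H]1[C@H]2C(=C)[C@@H](O[Si](C)(C)C(C)(C)C)C[C@@H](O[Si](CC)(CC)CC)[C@]2(C)CC[C@H]1C(=C)CO[Si](CC)(CC)CC
F5 | step 18 | 3β-(tert-butyldimethylsilyloxy)-1β,12-bis(triethylsilyloxy)eudesma-4(15),11(13)-dien-6α-yl 2-[(tert-butyldimethylsilyloxy)methyl]acrylate | C=C(CO[Si](C)(C)C(C)(C)C)C(=O)O[C@@H]1[C@H]2C(=C)[C@@H](O[Si](C)(C)C(C)(C)C)C[C@@H](O[Si](CC)(CC)CC)[C@]2(C)CC[C@H]1C(=C)CO[Si](CC)(CC)CC
F6 | step 18 | 12-hydroxy-3β-(tert-butyldimethylsilyloxy)-1β-(triethylsilyloxy)eudesma-4(15),11(13)-dien-6α-yl 2-[(tert-butyldimethylsilyloxy)methyl]acrylate | C=C(CO[Si](C)(C)C(C)(C)C)C(=O)O[C@@H]1[C@H]2C(=C)[C@@H](O[Si](C)(C)C(C)(C)C)C[C@@H](O[Si](CC)(CC)CC)[C@]2(C)CC[C@H]1C(=C)CO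
F7 | step 18 | 12-oxo-3β-(tert-butyldimethylsilyloxy)-1β-(triethylsilyloxy)eudesma-4(15),11(13)-dien-6α-yl 2-[(tert-butyldimethylsilyloxy)methyl]acrylate | C=C(CO[Si](C)(C)C(C)(C)C)C(=O)O[C@@H]1[C@H]2C(=C)[C@@H](O[Si](C)(C)C(C)(C)C)C[C@@H](O[Si](CC)(CC)CC)[C@]2(C)CC[C@H]1C(=C)C=O
F8 | step 18 | 6α-{2-[(tert-butyldimethylsilyloxy)methyl]acryloyloxy}-3β-(tert-butyldimethylsilyloxy)-1β-(triethylsilyloxy)eudesma-4(15),11(13)-dien-12-oic acid | C=C(CO[Si](C)(C)C(C)(C)C)C(=O)O[C@@H]1[C@H]2C(=C)[C@@H](O[Si](C)(C)C(C)(C)C)C[C@@H](O[Si](CC)(CC)CC)[C@]2(C)CC[C@H]1C(=C)C(=O)O
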